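**Strategy.** In chroman numbering (O1, C2, C3, C4), the pyran ring is disconnected at C3–C4, but not with O1–C2 in place, because a C3 nucleophile beta to O1 would expel the phenoxide. Since C2 carries two identical methyl groups, O1 is first parked on one of them. An O1–CH2–C(=CH2)–CH2Cl ether beside an aryl aldehyde closes a temporary seven-membered 1-benzoxepine by catalytic asymmetric Nozaki–Hiyama–Kishi allylation, forming C3–C4 and the C4 carbinol stereocentre in one operation. Reductive cleavage of the O1–CH2 bond with zerovalent palladium (the CH2 becomes a methyl group) and Markovnikov hydroalkoxylation of the resulting isobutenyl group by O1 then deliver the 2,2-dimethylchroman-4-ol.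

Key step: step 5

Remark: the target is (4R); the carbinol carbon keeps the descriptor R in compounds 9 to 13, since the priority order OH > aryl C > CH2 > H does not change.
Remark: the sense of induction of the chromium catalyst is checked in the first run; the ligand enantiomer used is the one that gives the configuration drawn.

Step 1
Reactants: 1 2-methylbenzene-1,3,5-triol; 2 3-phenylpropanoyl chloride
Product: 3 1-(2,4,6-trihydroxy-3-methylphenyl)-3-phenylpropan-1-one
Conditions: AlCl3 (3.5 equiv), PhNO2/CH2Cl2, 0 °C to 50 °C; aq. HCl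
Reagents that add atoms: none
Why: Friedel–Crafts C-acylation (with Fries rearrangement of any aryl ester formed first) of the electron-rich triol, whose two free ring positions are equivalent so that only one monoketone can form, and the acyl group deactivates the ring against a second acylation.

Step 2
Reactants: 3 1-(2,4,6-trihydroxy-3-methylphenyl)-3-phenylpropan-1-one
Product: 5 2,4,6-trihydroxy-3-methyl-5-(3-phenylpropanoyl)benzaldehyde, via iminium chloride 4 (not isolated)
Conditions: POCl3 (1.2 equiv), DMF (1.5 equiv), EtOAc, 0 °C to rt; then H2O, 50 °C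
Reagents that add atoms: N,N-dimethylformamide CN(C)C=O; water O
Why: Vilsmeier–Haack formylation at the only free ring carbon, which is flanked by two hydroxyl groups and should react at low temperature well before the ketone side chain, followed by hydrolysis of the iminium salt.

Step 3
Reactants: 5 2,4,6-trihydroxy-3-methyl-5-(3-phenylpropanoyl)benzaldehyde
Product: 6 2-hydroxy-5-methyl-3-(3-phenylpropanoyl)-4,6-bis(triisopropylsilyloxy)benzaldehyde
Conditions: iPr3SiCl (2.1 equiv), imidazole, DMF, 0 °C to rt
Reagents that add atoms: chlorotriisopropylsilane CC(C)[Si](Cl)(C(C)C)C(C)C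
Why: Regioselective O-silylation, in which the two hydroxyl groups that are each para to one carbonyl group are the more acidic and should react first, whereas the hydroxyl flanked by both carbonyl groups (the future O1) is the least acidic, the most strongly hydrogen-bonded and the most hindered and is left free.

Step 4
Reactants: 6 2-hydroxy-5-methyl-3-(3-phenylpropanoyl)-4,6-bis(triisopropylsilyloxy)benzaldehyde; 7 3-chloro-2-(chloromethyl)prop-1-ene (5 equiv)
Product: 8 2-{[2-(chloromethyl)prop-2-en-1-yl]oxy}-5-methyl-3-(3-phenylpropanoyl)-4,6-bis(triisopropylsilyloxy)benzaldehyde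
Conditions: K2CO3, NaI (cat.), MeCN, 45 °C
Reagents that add atoms: none
Why: Williamson etherification (iodide-catalysed SN2) of the single remaining phenol with an excess of the symmetric bis-allylic chloride, which suppresses double alkylation, under mild anhydrous carbonate conditions that should spare the hindered aryl silyl ethers.

Step 5
Reactants: 8 2-{[2-(chloromethyl)prop-2-en-1-yl]oxy}-5-methyl-3-(3-phenylpropanoyl)-4,6-bis(triisopropylsilyloxy)benzaldehyde
Product: 10 1-[(5R)-5-hydroxy-7-methyl-3-methylidene-6,8-bis(triisopropylsilyloxy)-2,3,4,5-tetrahydro-1-benzoxepin-9-yl]-3-phenylpropan-1-one, via trimethylsilyl ether 9 (not isolated)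
Conditions: CrCl2 (10 mol %), 1,8-bis(4-isopropyl-4,5-dihydrooxazol-2-yl)-3,6-diphenyl-9H-carbazole (12 mol %, the enantiomer that gives the (5R) alcohol), Mn powder, iPr2NEt, Me3SiCl, THF, rt, slow addition (0.01 M); then aq. citric acid, MeOH
Reagents that add atoms: none
Why: Divalent chromium inserts into the allylic C–Cl bond to give a trivalent allylchromium reagent with two equivalent CH2 termini, which adds to the neighbouring aldehyde through a six-membered chair transition state (intramolecular Nozaki–Hiyama–Kishi allylation, catalytic in chromium with Mn as terminal reductant); the closest known reactions are catalytic enantioselective methallylations of aryl aldehydes with bis(oxazolinyl)carbazole chromium catalysts and intramolecular Nozaki–Hiyama–Kishi allylations that form medium rings. The seven-membered 1-benzoxepine ring closes in the 7-exo-trig mode, the terminal allyl carbon (future C3) attacking the carbonyl carbon (future C4) while the double bond moves to the exocyclic position. The new carbinol stereocentre is set under catalyst control by the C2-symmetric ligand on chromium, which differentiates the two faces of the aldehyde held in the chair. Chemoselectivity for the aldehyde over the ketone should follow from the strong aldehyde preference of allylchromium reagents and from the ketone being flanked by two ortho oxygen substituents, and cyclisation over oligomerisation from the ortho tether and high dilution. Because O1 sits on the carbon attached to the central allyl carbon and not on a carbon beta to chromium, the phenoxide cannot be expelled, which is the reason for parking O1 on the future methyl group. Silyl transfer from Me3SiCl to the chromium alkoxide releases the catalyst, and the labile trimethylsilyl ether is hydrolysed on work-up while the aryl silyl ethers should stay.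

Step 6
Reactants: 10 1-[(5R)-5-hydroxy-7-methyl-3-methylidene-6,8-bis(triisopropylsilyloxy)-2,3,4,5-tetrahydro-1-benzoxepin-9-yl]-3-phenylpropan-1-one
Product: 11 1-{2-hydroxy-3-[(1R)-1-hydroxy-3-methylbut-3-en-1-yl]-5-methyl-4,6-bis(triisopropylsilyloxy)phenyl}-3-phenylpropan-1-one
Conditions: Pd(PPh3)4 (5 mol %), HCO2H, Et3N, THF, 40 °C
Reagents that add atoms: none
Why: Tsuji–Trost ionisation of the cyclic allylic aryl ether by zerovalent palladium (the ortho-acyl phenoxide is a good leaving group) and formate-mediated hydride transfer to the symmetric 2-substituted allyl ligand should open the temporary ring, turning the O1-bearing CH2 into a methyl group and leaving the homoallylic carbinol stereocentre untouched.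

Step 7
Reactants: 11 1-{2-hydroxy-3-[(1R)-1-hydroxy-3-methylbut-3-en-1-yl]-5-methyl-4,6-bis(triisopropylsilyloxy)phenyl}-3-phenylpropan-1-one
Product: 12 1-[(4R)-4-hydroxy-2,2,6-trimethyl-5,7-bis(triisopropylsilyloxy)-3,4-dihydro-2H-chromen-8-yl]-3-phenylpropan-1-one
Conditions: [N,N′-bis(3,5-di-tert-butylsalicylidene)-1,2-cyclohexanediaminato]cobalt (3 mol %), N-fluoro-2,4,6-trimethylpyridinium tetrafluoroborate (1.5 equiv), PhSiH3 (1.5 equiv), PhCF3, rt
Reagents that add atoms: none
Why: Cobalt-catalysed hydrogen-atom-transfer hydroalkoxylation (radical–polar crossover), in which Markovnikov hydrogen-atom transfer to the 1,1-disubstituted alkene gives a tertiary radical that is oxidised at cobalt and captured by the only free phenol (O1) in a six-membered ring closure, under near-neutral conditions that should not ionise the benzylic alcohol, whose own cyclisation would require a four-membered ring.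

Step 8
Reactants: 12 1-[(4R)-4-hydroxy-2,2,6-trimethyl-5,7-bis(triisopropylsilyloxy)-3,4-dihydro-2H-chromen-8-yl]-3-phenylpropan-1-one
Product: 13 1-[(4R)-4,5,7-trihydroxy-2,2,6-trimethyl-3,4-dihydro-2H-chromen-8-yl]-3-phenylpropan-1-one
Conditions: Bu4NF, AcOH, THF, 0 °C
Reagents that add atoms: none
Why: Fluoride-induced cleavage of the two aryl silyl ethers (desilylation driven by Si–F bond formation), buffered with acetic acid so that neither acid nor strong base reaches the ionisation-prone benzylic alcohol.

**Compound list**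

1 | 2-methylbenzene-1,3,5-triol | Cc1c(O)cc(O)cc1O | starting material
2 | 3-phenylpropanoyl chloride | O=C(Cl)CCc1ccccc1 | starting material
3 | 1-(2,4,6-trihydroxy-3-methylphenyl)-3-phenylpropan-1-one | Cc1c(O)cc(O)c(C(=O)CCc2ccccc2)c1O | intermediate
4 | N-[2,4,6-trihydroxy-3-methyl-5-(3-phenylpropanoyl)benzylidene]-N-methylmethanaminium chloride | Cc1c(O)c(C=[N+](C)C)c(O)c(C(=O)CCc2ccccc2)c1O.[Cl-] | intermediate
5 | 2,4,6-trihydroxy-3-methyl-5-(3-phenylpropanoyl)benzaldehyde | Cc1c(O)c(C=O)c(O)c(C(=O)CCc2ccccc2)c1O | intermediate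
6 | 2-hydroxy-5-methyl-3-(3-phenylpropanoyl)-4,6-bis(triisopropylsilyloxy)benzaldehyde | Cc1c(O[Si](C(C)C)(C(C)C)C(C)C)c(C=O)c(O)c(C(=O)CCc2ccccc2)c1O[Si](C(C)C)(C(C)C)C(C)C | intermediate
7 | 3-chloro-2-(chloromethyl)prop-1-ene | C=C(CCl)CCl | starting material
8 | 2-{[2-(chloromethyl)prop-2-en-1-yl]oxy}-5-methyl-3-(3-phenylpropanoyl)-4,6-bis(triisopropylsilyloxy)benzaldehyde | Cc1c(O[Si](C(C)C)(C(C)C)C(C)C)c(C=O)c(OCC(=C)CCl)c(C(=O)CCc2ccccc2)c1O[Si](C(C)C)(C(C)C)C(C)C | intermediate
9 | 1-[(5R)-7-methyl-3-methylidene-6,8-bis(triisopropylsilyloxy)-5-(trimethylsilyloxy)-2,3,4,5-tetrahydro-1-benzoxepin-9-yl]-3-phenylpropan-1-one | Cc1c(O[Si](C(C)C)(C(C)C)C(C)C)c2c(c(C(=O)CCc3ccccc3)c1O[Si](C(C)C)(C(C)C)C(C)C)OCC(=C)C[C@H]2O[Si](C)(C)C | intermediate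
10 | 1-[(5R)-5-hydroxy-7-methyl-3-methylidene-6,8-bis(triisopropylsilyloxy)-2,3,4,5-tetrahydro-1-benzoxepin-9-yl]-3-phenylpropan-1-one | Cc1c(O[Si](C(C)C)(C(C)C)C(C)C)c2c(c(C(=O)CCc3ccccc3)c1O[Si](C(C)C)(C(C)C)C(C)C)OCC(=C)C[C@H]2O | intermediate
11 | 1-{2-hydroxy-3-[(1R)-1-hydroxy-3-methylbut-3-en-1-yl]-5-methyl-4,6-bis(triisopropylsilyloxy)phenyl}-3-phenylpropan-1-one | Cc1c(O[Si](C(C)C)(C(C)C)C(C)C)c([C@H](O)CC(C)=C)c(O)c(C(=O)CCc2ccccc2)c1O[Si](C(C)C)(C(C)C)C(C)C | intermediate
12 | 1-[(4R)-4-hydroxy-2,2,6-trimethyl-5,7-bis(triisopropylsilyloxy)-3,4-dihydro-2H-chromen-8-yl]-3-phenylpropan-1-one | Cc1c(O[Si](C(C)C)(C(C)C)C(C)C)c2c(c(C(=O)CCc3ccccc3)c1O[Si](C(C)C)(C(C)C)C(C)C)OC(C)(C)C[C@H]2O | intermediate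
13 | 1-[(4R)-4,5,7-trihydroxy-2,2,6-trimethyl-3,4-dihydro-2H-chromen-8-yl]-3-phenylpropan-1-one | Cc1c(O)c(C(=O)CCc2ccccc2)c2c(c1O)[C@H](O)CC(C)(C)O2 | target

**Totals.** Total step count: 8. Longest linear sequence: 8 steps (1 to 13).

**Steps most likely to fail**

1. Step 5: the two aldehyde faces may be poorly differentiated in the constrained bicyclic transition state, or intermolecular coupling may compete. The fallback sets out from 8. Ligand-free ring closure with stoichiometric CrCl2 in THF should give the racemic 1-[5-hydroxy-7-methyl-3-methylidene-6,8-bis(triisopropylsilyloxy)-2,3,4,5-tetrahydro-1-benzoxepin-9-yl]-3-phenylpropan-1-one F1. Kinetic resolution by enantioselective acylation follows (isobutyric anhydride, iPr2NEt, benzotetramisole as chiral acyl-transfer catalyst, the antipode chosen so that the (5S) alcohol is acylated faster). It should convert the unwanted enantiomer into (5S)-7-methyl-3-methylidene-9-(3-phenylpropanoyl)-6,8-bis(triisopropylsilyloxy)-2,3,4,5-tetrahydro-1-benzoxepin-5-yl 2-methylpropanoate F2, which is separated. The remaining (5R) alcohol is compound 10, where the route is rejoined.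

2. Step 3: regiocontrol may be lost through silylation of the hydroxyl between the two carbonyl groups. The fallback sets out from 3, before formylation, so that each choice rests on a para relationship or on sterics.
   - Monosilylation (iPr3SiCl, imidazole) of the only non-chelated hydroxyl, para to the ketone, should give 1-[2,6-dihydroxy-3-methyl-4-(triisopropylsilyloxy)phenyl]-3-phenylpropan-1-one F3.
   - Williamson alkylation with 7 (K2CO3, MeCN) at the chelated hydroxyl next to the ring hydrogen, which is less hindered than the one next to the methyl group, should give 1-[6-{[2-(chloromethyl)prop-2-en-1-yl]oxy}-2-hydroxy-3-methyl-4-(triisopropylsilyloxy)phenyl]-3-phenylpropan-1-one F4.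
   - Vilsmeier–Haack formylation (POCl3, DMF, 0 °C) of the last ring position, para to the free hydroxyl, passes through N-[2-{[2-(chloromethyl)prop-2-en-1-yl]oxy}-4-hydroxy-5-methyl-3-(3-phenylpropanoyl)-6-(triisopropylsilyloxy)benzylidene]-N-methylmethanaminium chloride F5. Hydrolysis should give 2-{[2-(chloromethyl)prop-2-en-1-yl]oxy}-4-hydroxy-5-methyl-3-(3-phenylpropanoyl)-6-(triisopropylsilyloxy)benzaldehyde F6.
   - Silylation of the remaining hydroxyl (iPr3SiOTf, 2,6-lutidine) returns to 8.

3. Step 7: the tertiary radical may be reduced or lose a proton (net hydrogenation or alkene isomerisation) faster than the C–O bond forms. The fallback sets out from 11. Iodoetherification (I2, NaHCO3, MeCN, 0 °C; 6-exo attack of O1 at the tertiary carbon of the iodonium ion) should give 1-[(4R)-4-hydroxy-2-(iodomethyl)-2,6-dimethyl-5,7-bis(triisopropylsilyloxy)-3,4-dihydro-2H-chromen-8-yl]-3-phenylpropan-1-one F7 as a mixture of C2 epimers. Radical deiodination (Bu3SnH, AIBN, toluene, 80 °C) turns the iodomethyl group into the second methyl group, merges both epimers and comes back to the route at 12.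

**Further compounds**

F1 | step 5 | racemic 1-[5-hydroxy-7-methyl-3-methylidene-6,8-bis(triisopropylsilyloxy)-2,3,4,5-tetrahydro-1-benzoxepin-9-yl]-3-phenylpropan-1-one | Cc1c(O[Si](C(C)C)(C(C)C)C(C)C)c2c(c(C(=O)CCc3ccccc3)c1O[Si](C(C)C)(C(C)C)C(C)C)OCC(=C)CC2O
F2 | step 5 | (5S)-7-methyl-3-methylidene-9-(3-phenylpropanoyl)-6,8-bis(triisopropylsilyloxy)-2,3,4,5-tetrahydro-1-benzoxepin-5-yl 2-methylpropanoate | Cc1c(O[Si](C(C)C)(C(C)C)C(C)C)c2c(c(C(=O)CCc3ccccc3)c1O[Si](C(C)C)(C(C)C)C(C)C)OCC(=C)C[C@@H]2OC(=O)C(C)C
F3 | step 3 | 1-[2,6-dihydroxy-3-methyl-4-(triisopropylsilyloxy)phenyl]-3-phenylpropan-1-one | Cc1c(O[Si](C(C)C)(C(C)C)C(C)C)cc(O)c(C(=O)CCc2ccccc2)c1O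
F4 | step 3 | 1-[6-{[2-(chloromethyl)prop-2-en-1-yl]oxy}-2-hydroxy-3-methyl-4-(triisopropylsilyloxy)phenyl]-3-phenylpropan-1-one | Cc1c(O[Si](C(C)C)(C(C)C)C(C)C)cc(OCC(=C)CCl)c(C(=O)CCc2ccccc2)c1O
F5 | step 3 | N-[2-{[2-(chloromethyl)prop-2-en-1-yl]oxy}-4-hydroxy-5-methyl-3-(3-phenylpropanoyl)-6-(triisopropylsilyloxy)benzylidene]-N-methylmethanaminium chloride | Cc1c(O[Si](C(C)C)(C(C)C)C(C)C)c(C=[N+](C)C)c(OCC(=C)CCl)c(C(=O)CCc2ccccc2)c1O.[Cl-]
F6 | step 3 | 2-{[2-(chloromethyl)prop-2-en-1-yl]oxy}-4-hydroxy-5-methyl-3-(3-phenylpropanoyl)-6-(triisopropylsilyloxy)benzaldehyde | Cc1c(O[Si](C(C)C)(C(C)C)C(C)C)c(C=O)c(OCC(=C)CCl)c(C(=O)CCc2ccccc2)c1O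
F7 | step 7 | 1-[(4R)-4-hydroxy-2-(iodomethyl)-2,6-dimethyl-5,7-bis(triisopropylsilyloxy)-3,4-dihydro-2H-chromen-8-yl]-3-phenylpropan-1-one (C2 epimers) | Cc1c(O[Si](C(C)C)(C(C)C)C(C)C)c2c(c(C(=O)CCc3ccccc3)c1O[Si](C(C)C)(C(C)C)C(C)C)OC(C)(CI)C[C@H]2O
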